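The closed vessel at 0 °C, followed so far as the south run, is ours to act on at 4.0 d, and we must choose what it gets for the next 8.0 d.

| setting | south | east | flask |
|---|---|---|---|
| substrate | 20 mM | 20 mM | 20 mM |
| coupling partner | 0.50 equiv | 0.50 equiv | 0.500 equiv |
| temperature | 0 °C | −15 °C | 0 °C |
| remark | the very flask that is asked about, followed so far | run made earlier |  |
| time |  |  | 4.0 d |

| run | time / d | target / % |
|---|---|---|
| south | 0.333 | 25.3 |
| south | 0.500 | 31.1 |
| south | 0.833 | 37.9 |
| south | 1.67 | 39.7 |
| south | 2.50 | 33.4 |
| south | 4.00 | 26.4 |
| east | 0.625 | 7.7 |
| east | 1.04 | 12.2 |
| east | 1.67 | 20.4 |
| east | 4.00 | 33.8 |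
| east | 5.00 | 38.4 |
| east | 8.00 | 41.9 |

(readings scatter by 1 percentage point)

- green: at 4.0 d raise the temperature by 15 K, then wait 8.0 d
- grey: change nothing and wait 8.0 d more
- amber: at 4.0 d add coupling partner, 100% of the amount charged, then wait 8.0 d
- ochre: at 4.0 d take out 90% of the target then present, then wait 8.0 d

- target, in percent of the substrate first charged, at 4.0 d
- the remedy with the largest gain of target, or "none" below 2 percentage points (green / grey / amber / ochre / none)
- target present, with what was taken out counted in, in percent of the substrate first charged, after grey
- target present, with what was taken out counted in, in percent of the substrate first charged, after amber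

- a species is counted by the substrate in it: one self-condensation product counts as two
- target that was removed still counts
- steps thought possible: adduct -> target; substrate + coupling partner <-> adduct; 2 substrate -> self-condensation product; target <-> isomer of the product
- additions bring no volume worth counting

At 0.500 equiv the coupling partner is the limiting reagent. One coupling partner gives one adduct and one adduct gives one target, so in this flask target plus isomer of the product cannot pass 50.0%. We assume that this ceiling is reached by 1.67 d, after which the readings of the south run fall. The reading of 26.4% then gives 0.528, the target share: target divided by target plus isomer of the product. If the two interconvert first order at one temperature, this share follows the age of the product and not its amount.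

To see where the share ends, we set rate of fall against level, so that time drops out. In the readings of the south run, target falls by 0.0759 d⁻¹ of the charge around a level of 36.6%, then by 0.0467 d⁻¹ around 29.9%. The straight line through these meets zero fall at 19.3%, a rough reading given the scatter of 1 percentage point, and that is a plateau share of 0.386. Its slope makes 8.0 d worth 3.49 time constants, so we take the plateau as nearly reached.

Our reckoning is therefore about 26.4% now and 19.3% after grey. For ochre we reckon 33.9%, the target taken out plus the plateau share of the product left. Amber raises the ceiling to 100%, and for it we reckon 38.6%, provided the substrate has survived. The readings of the east run show no fall up to 8.00 d, so they give no plateau and we leave green unreckoned. We choose to charge coupling partner, since 38.6% stands above the 33.9% of ochre.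

The forecast gives 26.4%, 18.5% after grey and 34% after amber, which lies below our figure, and it chooses amber: “Amber narrowly beats ochre, an uncertain call.”

The flask gives 27.6%, 19.1% after grey and 39.6% after amber, and amber has the largest gain, 12 points.

    adduct → target (k = 0.290 h⁻¹, Ea = 94.0 kJ mol⁻¹)
    substrate + coupling partner ⇌ adduct (K = 54.0 L mol⁻¹, k = 34.0 L mol⁻¹ h⁻¹, Ea = 66.0 kJ mol⁻¹, ΔH = −31.0 kJ mol⁻¹)
    2 substrate → self-condensation product (k = 0.00680 L mol⁻¹ h⁻¹, Ea = 68.0 kJ mol⁻¹)
    target ⇌ isomer of the product (K = 1.70, k = 0.00920 h⁻¹, Ea = 100 kJ mol⁻¹, ΔH = −30.0 kJ mol⁻¹)
    (constants at 0 °C)

In this flask the half-life of substrate by the forward coupling step alone, 0.17 d at 0.103 d, is shorter than the relaxation half-life of target and isomer of the product, 1.98 d, and at 4.00 d it holds 27.6% of target beside 22.3% of isomer of the product, a target share of 0.553. The neighbour flask with 1.20 equiv of coupling partner keeps 0.51% of its substrate at 4.00 d, so our share of 0.528 puts its target at 52.8% of the charge, and at that time it holds 55.7%.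

(The readings stem from a simulated flask from invented constants; noise was put on by code.)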